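**Plan** (atom labels O1, C2, C3, C3a, C4–C7, C7a are those of the 2,3-dihydrobenzofuran of the target)

- Retrosynthesis: the acetate, the angelate and the acrylate (C2–C(=CH2)CO2Me ⇐ C2–C≡CH ⇐ C2–CH2OH) are taken off first. The benzene ring is then cut at C3a–C7a, C4–C5 and C6–C7 into a 1,6-diyne (silyl ynol ether C7≡C7a–O1 plus the ethynyl group C4≡C3a on C3) and the alkyne C5≡C6 of protected (S)-but-3-yn-2-ol.
- Enabling feature: O1–C2–C3 is a three-atom tether between C7a and C3a, and the benzene ring carries O1 (C7a), C3 (C3a) and the carbinol side chain (C5) in a 1,2,4-pattern. One [2+2+2] event can therefore close the benzene ring and the dihydrofuran ring together. C2–C3 is a threo-diol flanked by C3a and the C2 side-chain carbon, which are the four carbons of L-tartaric acid.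
- Forward order: diethyl L-tartrate → mono-PMB ether → hydroxyl-directed reduction of one ester → other ester to the C3 ethynyl group → ynol ether on O1 from trichloroethylene → cyclotrimerisation (both rings at once) → C7 desilylation, C2–CH2OH → CHO → C≡CH → acrylate → angelate → acetate.
- Stereochemistry: C2 and C3 are the carbinol carbons of (2R,3R)-tartrate and no bond to them is made or broken (the labels become 2S,3S only through CIP priority changes). The side-chain carbinol comes from (S)-but-3-yn-2-ol, and the Z double bond from angelic acid.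

Key step: step 9

Remark on the chemistry: an alkynyl ether whose oxygen sits on a propargylic carbon is expected to undergo a [3,3] shift to an allenylketene below room temperature. C2 therefore carries a silyloxymethyl group, not an ethynyl group, while the ynol ether is present, and the C2 alkyne is made after the arene.

Step 1
Reactants: 1 diethyl L-tartrate
Product: 2 diethyl (2R,3R)-2-hydroxy-3-[(4-methoxybenzyl)oxy]butanedioate
Conditions: PMBCl (1.1 equiv), Ag2O (1.5 equiv), CH2Cl2, rt, dark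
Reagents that add atoms: 4-methoxybenzyl chloride COc1ccc(CCl)cc1
Why: Ag2O-mediated Williamson-type monoalkylation of a twofold-symmetric diol should give one mono-ether whichever hydroxyl reacts, and the non-basic conditions spare the α-stereocentres.

Step 2
Reactants: 2 diethyl (2R,3R)-2-hydroxy-3-[(4-methoxybenzyl)oxy]butanedioate
Product: 3 ethyl (2R,3S)-3,4-dihydroxy-2-[(4-methoxybenzyl)oxy]butanoate
Conditions: BH3·SMe2 (1.05 equiv), NaBH4 (5 mol %), THF, 0 °C to rt; MeOH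
Reagents that add atoms: none
Why: hydroxyl-directed borane reduction (Saito conditions) should reduce only the ester α to the free hydroxyl through its alkoxyborane, which tells the two ends of the tartrate apart without touching a stereocentre.

Step 3
Reactants: 3 ethyl (2R,3S)-3,4-dihydroxy-2-[(4-methoxybenzyl)oxy]butanoate
Product: 5 ethyl (2R,3S)-4-[(tert-butyldiphenylsilyl)oxy]-2-[(4-methoxybenzyl)oxy]-3-[(triethylsilyl)oxy]butanoate, via mono-TBDPS ether 4 (not isolated)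
Conditions: TBDPSCl, imidazole, DMF, 0 °C; then Et3SiCl, rt (crude 3 used at once)
Reagents that add atoms: tert-butyl(chloro)diphenylsilane CC(C)(C)[Si](Cl)(c1ccccc1)c1ccccc1; chlorotriethylsilane CC[Si](Cl)(CC)CC
Why: silyl ether formation in which the bulky TBDPSCl takes the primary hydroxyl (forestalling γ-lactonisation) and Et3SiCl then caps the secondary one as a temporary group.

Step 4
Reactants: 5 ethyl (2R,3S)-4-[(tert-butyldiphenylsilyl)oxy]-2-[(4-methoxybenzyl)oxy]-3-[(triethylsilyl)oxy]butanoate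
Product: 7 (2S,3S)-1-[(tert-butyldiphenylsilyl)oxy]-3-[(4-methoxybenzyl)oxy]-2-[(triethylsilyl)oxy]pent-4-yne, via aldehyde 6 (not isolated)
Conditions: i-Bu2AlH (1.1 equiv), CH2Cl2, −78 °C; then MeOH, K2CO3, MeC(O)C(N2)P(O)(OMe)2, −78 °C to rt
Reagents that add atoms: dimethyl (1-diazo-2-oxopropyl)phosphonate CC(=O)C(=[N+]=[N-])P(=O)(OC)OC
Why: partial ester reduction to the aluminium hemiacetal followed in the same flask by Ohira–Bestmann (Seyferth–Gilbert) homologation is established for fully O-protected α,β-dialkoxy esters and should leave the α-centre (future C3) intact.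

Step 5
Reactants: 7 (2S,3S)-1-[(tert-butyldiphenylsilyl)oxy]-3-[(4-methoxybenzyl)oxy]-2-[(triethylsilyl)oxy]pent-4-yne
Product: 9 (2S,3S)-1-[(tert-butyldiphenylsilyl)oxy]-3-[(4-methoxybenzyl)oxy]-5-(trimethylsilyl)pent-4-yn-2-ol, via C-silylated triethylsilyl ether 8 (not isolated)
Conditions: n-BuLi, THF, −78 °C; Me3SiCl; work-up; then PPTS, MeOH, 0 °C
Reagents that add atoms: chlorotrimethylsilane C[Si](C)(C)Cl
Why: acetylide silylation masks the alkyne C–H for the next step, and acid-catalysed methanolysis then removes only the secondary triethylsilyl ether, which is far more acid-labile than the TBDPS ether, the PMB ether or the alkynylsilane.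

Step 6
Reactants: 9 (2S,3S)-1-[(tert-butyldiphenylsilyl)oxy]-3-[(4-methoxybenzyl)oxy]-5-(trimethylsilyl)pent-4-yn-2-ol; 10 trichloroethylene
Product: 13 (2S,3S)-1-[(tert-butyldiphenylsilyl)oxy]-3-[(4-methoxybenzyl)oxy]-2-{[(triethylsilyl)ethynyl]oxy}-5-(trimethylsilyl)pent-4-yne, via dichlorovinyl ether 11 (not isolated), via lithium alkoxyacetylide 12 (not isolated)
Conditions: KH, THF, 0 °C; Cl2C=CHCl, −50 °C to rt; then n-BuLi (2.5 equiv), −78 to −40 °C; Et3SiCl, −78 to 0 °C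
Reagents that add atoms: chlorotriethylsilane CC[Si](Cl)(CC)CC
Why: Greene ynol ether synthesis, in which the alkoxide adds to dichloroacetylene formed in situ, n-BuLi then effects elimination and chlorine–lithium exchange, and the acetylide is silylated at carbon; the bulky TBDPS group is chosen to resist O-to-O silyl migration in the alkoxide.

Step 7
Reactants: 13 (2S,3S)-1-[(tert-butyldiphenylsilyl)oxy]-3-[(4-methoxybenzyl)oxy]-2-{[(triethylsilyl)ethynyl]oxy}-5-(trimethylsilyl)pent-4-yne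
Product: 14 (2S,3S)-1-[(tert-butyldiphenylsilyl)oxy]-3-[(4-methoxybenzyl)oxy]-2-{[(triethylsilyl)ethynyl]oxy}pent-4-yne
Conditions: K2CO3 (0.2 equiv), MeOH–THF, 0 °C, stopped at full conversion of 13
Reagents that add atoms: none
Why: base-catalysed methanolysis of an alkynylsilane is much faster for SiMe3 than for SiEt3, so with catalytic base at 0 °C only the carbon alkyne should be unmasked while the triethylsilyl ynol ether stays.

Step 8
Reactants: 15 (S)-but-3-yn-2-ol
Product: 16 (S)-3-[(triisopropylsilyl)oxy]but-1-yne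
Conditions: i-Pr3SiOTf, 2,6-lutidine, CH2Cl2, 0 °C
Reagents that add atoms: triisopropylsilyl trifluoromethanesulfonate CC(C)[Si](OS(=O)(=O)C(F)(F)F)(C(C)C)C(C)C
Why: standard silyl ether formation at oxygen, which cannot affect the carbinol configuration; the triisopropylsilyl group is chosen to survive the later base and fluoride steps.

Step 9
Reactants: 14 (2S,3S)-1-[(tert-butyldiphenylsilyl)oxy]-3-[(4-methoxybenzyl)oxy]-2-{[(triethylsilyl)ethynyl]oxy}pent-4-yne; 16 (S)-3-[(triisopropylsilyl)oxy]but-1-yne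
Product: 17 (2S,3S)-2-{[(tert-butyldiphenylsilyl)oxy]methyl}-3-[(4-methoxybenzyl)oxy]-7-(triethylsilyl)-5-{(1S)-1-[(triisopropylsilyl)oxy]ethyl}-2,3-dihydrobenzofuran
Conditions: Cp*RuCl(cod) (10 mol %), 16 (4 equiv), ClCH2CH2Cl, rt, slow addition of 14
Reagents that add atoms: none
Why: Proposed new method: Cp*RuCl(cod) (divalent ruthenium) is expected to couple the two tethered alkynes of 14 oxidatively through their inner carbons (C7a–C3a) to a ruthenacycle fused to the nascent O1–C2–C3 ring, after which 16 inserts at the unhindered C4 end and reductive elimination forms C4–C5 and C6–C7 and releases the arene. The closest known reactions are the Cp*RuCl(cod)-catalysed cyclotrimerisation of 1,6-diynes with terminal alkynes, the rhodium-catalysed cyclisation of ynamide-tethered diynes to indolines and the CpCo-mediated cocyclisation of silyl(alkoxy)acetylenes; an alkynyl ether as one arm of a tethered diyne is not documented. The dihydrofuran ring closes in the oxidative coupling (five-membered, both alkynes exo to the new ring) and the benzene ring by the [2+2+2] union of the three alkynes; no stereocentre is formed, and C2, C3 and the carbinol carbon are not touched. The side chain should go to C5 by the meta rule for diynes substituted at one terminus, the SiEt3 group on C7 keeping the bulky substituent of 16 away from C6. Cross-coupling over homo-coupling is favoured by slow addition of 14 to an excess of 16, and no sigmatropic shift of the ynol ether is possible because O1 sits on a carbon without an unsaturated neighbour.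

Step 10
Reactants: 17 (2S,3S)-2-{[(tert-butyldiphenylsilyl)oxy]methyl}-3-[(4-methoxybenzyl)oxy]-7-(triethylsilyl)-5-{(1S)-1-[(triisopropylsilyl)oxy]ethyl}-2,3-dihydrobenzofuran
Product: 18 [(2S,3S)-3-[(4-methoxybenzyl)oxy]-7-(triethylsilyl)-5-{(1S)-1-[(triisopropylsilyl)oxy]ethyl}-2,3-dihydrobenzofuran-2-yl]methanol
Conditions: Bu4NF (1.1 equiv), THF, 0 °C
Reagents that add atoms: none
Why: fluoride-mediated silyl ether cleavage, in which the primary TBDPS ether should go well before the hindered secondary triisopropylsilyl ether and the aryl–silicon bond.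

Step 11
Reactants: 18 [(2S,3S)-3-[(4-methoxybenzyl)oxy]-7-(triethylsilyl)-5-{(1S)-1-[(triisopropylsilyl)oxy]ethyl}-2,3-dihydrobenzofuran-2-yl]methanol
Product: 19 [(2S,3S)-3-[(4-methoxybenzyl)oxy]-5-{(1S)-1-[(triisopropylsilyl)oxy]ethyl}-2,3-dihydrobenzofuran-2-yl]methanol
Conditions: KOSiMe3 (0.3 equiv), DMSO, H2O (10 equiv), 60 °C
Reagents that add atoms: none
Why: silanolate-catalysed protodesilylation of an arylsilane in wet DMSO (attack at silicon, protonation of the aryl carbon ortho to O1) avoids acid, which would ionise the two benzylic C–O bonds.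

Step 12
Reactants: 19 [(2S,3S)-3-[(4-methoxybenzyl)oxy]-5-{(1S)-1-[(triisopropylsilyl)oxy]ethyl}-2,3-dihydrobenzofuran-2-yl]methanol
Product: 20 (2R,3S)-3-[(4-methoxybenzyl)oxy]-5-{(1S)-1-[(triisopropylsilyl)oxy]ethyl}-2,3-dihydrobenzofuran-2-carbaldehyde
Conditions: Dess–Martin periodinane, NaHCO3, CH2Cl2, 0 °C to rt; used at once
Reagents that add atoms: none
Why: buffered Dess–Martin oxidation should give the α-aryloxy aldehyde under neutral conditions without epimerisation (the 2R label is a CIP change only).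

Step 13
Reactants: 20 (2R,3S)-3-[(4-methoxybenzyl)oxy]-5-{(1S)-1-[(triisopropylsilyl)oxy]ethyl}-2,3-dihydrobenzofuran-2-carbaldehyde
Product: 21 (2S,3S)-2-ethynyl-3-[(4-methoxybenzyl)oxy]-5-{(1S)-1-[(triisopropylsilyl)oxy]ethyl}-2,3-dihydrobenzofuran
Conditions: MeC(O)C(N2)P(O)(OMe)2, K2CO3, MeOH, 0 °C (reagent and base premixed)
Reagents that add atoms: dimethyl (1-diazo-2-oxopropyl)phosphonate CC(=O)C(=[N+]=[N-])P(=O)(OC)OC
Why: Ohira–Bestmann homologation at 0 °C with the preformed reagent anion should add to the aldehyde faster than C2 is enolised, so the cis relationship is kept.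

Step 14
Reactants: 21 (2S,3S)-2-ethynyl-3-[(4-methoxybenzyl)oxy]-5-{(1S)-1-[(triisopropylsilyl)oxy]ethyl}-2,3-dihydrobenzofuran
Product: 22 methyl 2-[(2S,3S)-3-[(4-methoxybenzyl)oxy]-5-{(1S)-1-[(triisopropylsilyl)oxy]ethyl}-2,3-dihydrobenzofuran-2-yl]acrylate
Conditions: Pd(OAc)2 (3 mol %), 2-PyPPh2 (30 mol %), MsOH (15 mol %), CO (5 bar), MeOH–CH2Cl2, 40 °C
Reagents that add atoms: carbon monoxide [C-]#[O+]; methanol CO
Why: palladium-catalysed Markovnikov hydromethoxycarbonylation of a terminal alkyne with the 2-pyridylphosphine ligand gives the 2-substituted acrylate, and keeping the acid below the ligand loading leaves only a pyridinium-buffered medium for the benzylic ethers.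

Step 15
Reactants: 22 methyl 2-[(2S,3S)-3-[(4-methoxybenzyl)oxy]-5-{(1S)-1-[(triisopropylsilyl)oxy]ethyl}-2,3-dihydrobenzofuran-2-yl]acrylate
Product: 23 methyl 2-[(2S,3S)-5-[(1S)-1-hydroxyethyl]-3-[(4-methoxybenzyl)oxy]-2,3-dihydrobenzofuran-2-yl]acrylate
Conditions: Bu4NF, AcOH (1:1), THF, 0 °C to rt
Reagents that add atoms: none
Why: fluoride cleavage of the silyl ether, buffered with acetic acid so that the γ-proton of the acrylate at C2 is not removed and the C3 ether is not eliminated.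

Step 16
Reactants: 23 methyl 2-[(2S,3S)-5-[(1S)-1-hydroxyethyl]-3-[(4-methoxybenzyl)oxy]-2,3-dihydrobenzofuran-2-yl]acrylate
Product: 24 (1S)-1-[(2S,3S)-2-(3-methoxy-3-oxoprop-1-en-2-yl)-3-[(4-methoxybenzyl)oxy]-2,3-dihydrobenzofuran-5-yl]ethyl (Z)-2-methylbut-2-enoate
Conditions: angelic acid, 2,4,6-Cl3C6H2COCl, Et3N, toluene, rt; then 23, 70 °C
Reagents that add atoms: angelic acid C/C=C(/C)C(=O)O
Why: Yamaguchi-type esterification through the mixed trichlorobenzoic anhydride without a nucleophilic catalyst is the established way to keep the Z geometry of angelates, and O-acylation retains the carbinol configuration.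

Step 17
Reactants: 24 (1S)-1-[(2S,3S)-2-(3-methoxy-3-oxoprop-1-en-2-yl)-3-[(4-methoxybenzyl)oxy]-2,3-dihydrobenzofuran-5-yl]ethyl (Z)-2-methylbut-2-enoate
Product: 25 (1S)-1-[(2S,3S)-3-hydroxy-2-(3-methoxy-3-oxoprop-1-en-2-yl)-2,3-dihydrobenzofuran-5-yl]ethyl (Z)-2-methylbut-2-enoate
Conditions: DDQ, CH2Cl2–pH 7 buffer, 0 °C
Reagents that add atoms: none
Why: oxidative PMB ether cleavage, placed after the esterification because the acyloxy group deactivates the side-chain benzylic C–H toward hydride abstraction, so DDQ should attack the p-methoxybenzyl CH2 first.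

Step 18
Reactants: 25 (1S)-1-[(2S,3S)-3-hydroxy-2-(3-methoxy-3-oxoprop-1-en-2-yl)-2,3-dihydrobenzofuran-5-yl]ethyl (Z)-2-methylbut-2-enoate
Product: 26 (1S)-1-[(2S,3S)-3-acetoxy-2-(3-methoxy-3-oxoprop-1-en-2-yl)-2,3-dihydrobenzofuran-5-yl]ethyl (Z)-2-methylbut-2-enoate (CNP0168827.1)
Conditions: Ac2O, pyridine, DMAP (cat.), CH2Cl2, 0 °C to rt
Reagents that add atoms: acetic anhydride CC(=O)OC(C)=O
Why: acetylation of the C3 alcohol at oxygen, which leaves C3 and the neighbouring esters unchanged.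

**Compound list**

1 | diethyl L-tartrate | CCOC(=O)[C@H](O)[C@@H](O)C(=O)OCC | starting material
2 | diethyl (2R,3R)-2-hydroxy-3-[(4-methoxybenzyl)oxy]butanedioate | CCOC(=O)[C@H](O)[C@@H](OCc1ccc(OC)cc1)C(=O)OCC | intermediate
3 | ethyl (2R,3S)-3,4-dihydroxy-2-[(4-methoxybenzyl)oxy]butanoate | OC[C@H](O)[C@@H](OCc1ccc(OC)cc1)C(=O)OCC | intermediate
4 | ethyl (2R,3S)-4-[(tert-butyldiphenylsilyl)oxy]-3-hydroxy-2-[(4-methoxybenzyl)oxy]butanoate | CC(C)(C)[Si](c1ccccc1)(c1ccccc1)OC[C@H](O)[C@@H](OCc1ccc(OC)cc1)C(=O)OCC | intermediate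
5 | ethyl (2R,3S)-4-[(tert-butyldiphenylsilyl)oxy]-2-[(4-methoxybenzyl)oxy]-3-[(triethylsilyl)oxy]butanoate | CC(C)(C)[Si](c1ccccc1)(c1ccccc1)OC[C@H](O[Si](CC)(CC)CC)[C@@H](OCc1ccc(OC)cc1)C(=O)OCC | intermediate
6 | (2R,3S)-4-[(tert-butyldiphenylsilyl)oxy]-2-[(4-methoxybenzyl)oxy]-3-[(triethylsilyl)oxy]butanal | CC(C)(C)[Si](c1ccccc1)(c1ccccc1)OC[C@H](O[Si](CC)(CC)CC)[C@@H](OCc1ccc(OC)cc1)C=O | intermediate
7 | (2S,3S)-1-[(tert-butyldiphenylsilyl)oxy]-3-[(4-methoxybenzyl)oxy]-2-[(triethylsilyl)oxy]pent-4-yne | CC(C)(C)[Si](c1ccccc1)(c1ccccc1)OC[C@H](O[Si](CC)(CC)CC)[C@@H](OCc1ccc(OC)cc1)C#C | intermediate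
8 | (2S,3S)-1-[(tert-butyldiphenylsilyl)oxy]-3-[(4-methoxybenzyl)oxy]-2-[(triethylsilyl)oxy]-5-(trimethylsilyl)pent-4-yne | CC(C)(C)[Si](c1ccccc1)(c1ccccc1)OC[C@H](O[Si](CC)(CC)CC)[C@@H](OCc1ccc(OC)cc1)C#C[Si](C)(C)C | intermediate
9 | (2S,3S)-1-[(tert-butyldiphenylsilyl)oxy]-3-[(4-methoxybenzyl)oxy]-5-(trimethylsilyl)pent-4-yn-2-ol | CC(C)(C)[Si](c1ccccc1)(c1ccccc1)OC[C@H](O)[C@@H](OCc1ccc(OC)cc1)C#C[Si](C)(C)C | intermediate
10 | trichloroethylene | ClC=C(Cl)Cl | starting material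
11 | (2S,3S)-1-[(tert-butyldiphenylsilyl)oxy]-2-{[(E)-1,2-dichlorovinyl]oxy}-3-[(4-methoxybenzyl)oxy]-5-(trimethylsilyl)pent-4-yne | CC(C)(C)[Si](c1ccccc1)(c1ccccc1)OC[C@H](O/C(Cl)=C\Cl)[C@@H](OCc1ccc(OC)cc1)C#C[Si](C)(C)C | intermediate
12 | lithium {[(2S,3S)-1-[(tert-butyldiphenylsilyl)oxy]-3-[(4-methoxybenzyl)oxy]-5-(trimethylsilyl)pent-4-yn-2-yl]oxy}ethynide | CC(C)(C)[Si](c1ccccc1)(c1ccccc1)OC[C@H](OC#C[Li])[C@@H](OCc1ccc(OC)cc1)C#C[Si](C)(C)C | intermediate
13 | (2S,3S)-1-[(tert-butyldiphenylsilyl)oxy]-3-[(4-methoxybenzyl)oxy]-2-{[(triethylsilyl)ethynyl]oxy}-5-(trimethylsilyl)pent-4-yne | CC(C)(C)[Si](c1ccccc1)(c1ccccc1)OC[C@H](OC#C[Si](CC)(CC)CC)[C@@H](OCc1ccc(OC)cc1)C#C[Si](C)(C)C | intermediate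
14 | (2S,3S)-1-[(tert-butyldiphenylsilyl)oxy]-3-[(4-methoxybenzyl)oxy]-2-{[(triethylsilyl)ethynyl]oxy}pent-4-yne | CC(C)(C)[Si](c1ccccc1)(c1ccccc1)OC[C@H](OC#C[Si](CC)(CC)CC)[C@@H](OCc1ccc(OC)cc1)C#C | intermediate
15 | (S)-but-3-yn-2-ol | C#C[C@H](C)O | starting material
16 | (S)-3-[(triisopropylsilyl)oxy]but-1-yne | C#C[C@H](C)O[Si](C(C)C)(C(C)C)C(C)C | intermediate
17 | (2S,3S)-2-{[(tert-butyldiphenylsilyl)oxy]methyl}-3-[(4-methoxybenzyl)oxy]-7-(triethylsilyl)-5-{(1S)-1-[(triisopropylsilyl)oxy]ethyl}-2,3-dihydrobenzofuran | CC(C)(C)[Si](c3ccccc3)(c3ccccc3)OC[C@@H]1Oc2c([Si](CC)(CC)CC)cc([C@H](C)O[Si](C(C)C)(C(C)C)C(C)C)cc2[C@@H]1OCc3ccc(OC)cc3 | intermediate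
18 | [(2S,3S)-3-[(4-methoxybenzyl)oxy]-7-(triethylsilyl)-5-{(1S)-1-[(triisopropylsilyl)oxy]ethyl}-2,3-dihydrobenzofuran-2-yl]methanol | OC[C@@H]1Oc2c([Si](CC)(CC)CC)cc([C@H](C)O[Si](C(C)C)(C(C)C)C(C)C)cc2[C@@H]1OCc3ccc(OC)cc3 | intermediate
19 | [(2S,3S)-3-[(4-methoxybenzyl)oxy]-5-{(1S)-1-[(triisopropylsilyl)oxy]ethyl}-2,3-dihydrobenzofuran-2-yl]methanol | OC[C@@H]1Oc2ccc([C@H](C)O[Si](C(C)C)(C(C)C)C(C)C)cc2[C@@H]1OCc3ccc(OC)cc3 | intermediate
20 | (2R,3S)-3-[(4-methoxybenzyl)oxy]-5-{(1S)-1-[(triisopropylsilyl)oxy]ethyl}-2,3-dihydrobenzofuran-2-carbaldehyde | O=C[C@@H]1Oc2ccc([C@H](C)O[Si](C(C)C)(C(C)C)C(C)C)cc2[C@@H]1OCc3ccc(OC)cc3 | intermediate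
21 | (2S,3S)-2-ethynyl-3-[(4-methoxybenzyl)oxy]-5-{(1S)-1-[(triisopropylsilyl)oxy]ethyl}-2,3-dihydrobenzofuran | C#C[C@@H]1Oc2ccc([C@H](C)O[Si](C(C)C)(C(C)C)C(C)C)cc2[C@@H]1OCc3ccc(OC)cc3 | intermediate
22 | methyl 2-[(2S,3S)-3-[(4-methoxybenzyl)oxy]-5-{(1S)-1-[(triisopropylsilyl)oxy]ethyl}-2,3-dihydrobenzofuran-2-yl]acrylate | C=C(C(=O)OC)[C@@H]1Oc2ccc([C@H](C)O[Si](C(C)C)(C(C)C)C(C)C)cc2[C@@H]1OCc3ccc(OC)cc3 | intermediate
23 | methyl 2-[(2S,3S)-5-[(1S)-1-hydroxyethyl]-3-[(4-methoxybenzyl)oxy]-2,3-dihydrobenzofuran-2-yl]acrylate | C=C(C(=O)OC)[C@@H]1Oc2ccc([C@H](C)O)cc2[C@@H]1OCc3ccc(OC)cc3 | intermediate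
24 | (1S)-1-[(2S,3S)-2-(3-methoxy-3-oxoprop-1-en-2-yl)-3-[(4-methoxybenzyl)oxy]-2,3-dihydrobenzofuran-5-yl]ethyl (Z)-2-methylbut-2-enoate | C=C(C(=O)OC)[C@@H]1Oc2ccc([C@H](C)OC(=O)/C(C)=C\C)cc2[C@@H]1OCc3ccc(OC)cc3 | intermediate
25 | (1S)-1-[(2S,3S)-3-hydroxy-2-(3-methoxy-3-oxoprop-1-en-2-yl)-2,3-dihydrobenzofuran-5-yl]ethyl (Z)-2-methylbut-2-enoate | C=C(C(=O)OC)[C@@H]1Oc2ccc([C@H](C)OC(=O)/C(C)=C\C)cc2[C@@H]1O | intermediate
26 | (1S)-1-[(2S,3S)-3-acetoxy-2-(3-methoxy-3-oxoprop-1-en-2-yl)-2,3-dihydrobenzofuran-5-yl]ethyl (Z)-2-methylbut-2-enoate (CNP0168827.1) | C=C(C(=O)OC)[C@@H]1Oc2ccc([C@H](C)OC(=O)/C(C)=C\C)cc2[C@@H]1OC(C)=O | target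

**Step count**

Total: 18 steps. Longest linear sequence: 17 steps (steps 1–7 and 9–18; step 8 is a one-step branch).

**Steps most likely to fail**

1. Step 9 (the proposed new method). The electron-rich ynol ether may divert the ruthenium catalyst into unproductive carbene or ketene-type pathways, the silylated terminus may slow the oxidative coupling so that 16 trimerises instead, or 16 may insert with the wrong orientation. Fallback with known reactions only, setting out from 9 and returning at 17; O1 is introduced after the arene is built, so no alkynyl ether is needed.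
   - The hydroxyl group of 9 is inverted by a Mitsunobu reaction with 4-nitrobenzoic acid (PPh3, DIAD, THF) to the (2R)-4-nitrobenzoate F1.
   - K2CO3 in MeOH removes the ester and the C-silyl group to give the (2R)-alcohol F2.
   - Silylation with chlorodiisopropyl[(triethylsilyl)ethynyl]silane (imidazole, DMF) gives the silyl-ether-tethered diyne F3.
   - The documented temporary-silicon-tether cocyclisation with 16 (CpCo(CO)2, hν, toluene, reflux) gives the benzoxasiline F4, the bulky SiEt3 terminus again directing the side chain to the meta position.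
   - Tamao–Fleming oxidation of the aryl–silicon bond (KF, KHCO3, H2O2, THF–MeOH) gives the phenol F5.
   - Intramolecular Mitsunobu etherification (PPh3, DIAD) closes O1–C2 with inversion, which restores the (2S) configuration and gives 17.

2. Step 11. The C7–Si bond of this electron-rich arene may cleave too slowly, and forcing the base may start to remove the triisopropylsilyl ether or eliminate the C3 ether toward the benzofuran. Fallback from 18 to 19 by electrophilic substitution and reduction instead of nucleophilic cleavage: ipso-iododesilylation with iodine monochloride (CH2Cl2, −78 °C) gives the 7-iodide F6; iodine–magnesium exchange (i-PrMgCl·LiCl, THF, −20 °C) and protonation with MeOH then gives 19.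

3. Step 13. Under K2CO3 in MeOH the aldehyde may epimerise at C2 (toward the trans isomer) or lose the C3 ether by β-elimination toward the aromatic benzofuran before it is homologated. Fallback from 20 to 21 that avoids base on the aldehyde: Corey–Fuchs olefination (CBr4, PPh3, Et3N, CH2Cl2, 0 °C) gives the 1,1-dibromoalkene F7, and n-BuLi (THF, −78 °C; then NH4Cl) converts it to 21.

**Further compounds**

F1 | step 9 | (2R,3S)-1-[(tert-butyldiphenylsilyl)oxy]-3-[(4-methoxybenzyl)oxy]-5-(trimethylsilyl)pent-4-yn-2-yl 4-nitrobenzoate | CC(C)(C)[Si](c1ccccc1)(c1ccccc1)OC[C@@H](OC(=O)c1ccc(cc1)[N+](=O)[O-])[C@@H](OCc1ccc(OC)cc1)C#C[Si](C)(C)C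
F2 | step 9 | (2R,3S)-1-[(tert-butyldiphenylsilyl)oxy]-3-[(4-methoxybenzyl)oxy]pent-4-yn-2-ol | CC(C)(C)[Si](c1ccccc1)(c1ccccc1)OC[C@@H](O)[C@@H](OCc1ccc(OC)cc1)C#C
F3 | step 9 | (2R,3S)-1-[(tert-butyldiphenylsilyl)oxy]-2-({diisopropyl[(triethylsilyl)ethynyl]silyl}oxy)-3-[(4-methoxybenzyl)oxy]pent-4-yne | CC(C)(C)[Si](c1ccccc1)(c1ccccc1)OC[C@@H](O[Si](C(C)C)(C(C)C)C#C[Si](CC)(CC)CC)[C@@H](OCc1ccc(OC)cc1)C#C
F4 | step 9 | (3R,4S)-3-{[(tert-butyldiphenylsilyl)oxy]methyl}-1,1-diisopropyl-4-[(4-methoxybenzyl)oxy]-8-(triethylsilyl)-6-{(1S)-1-[(triisopropylsilyl)oxy]ethyl}-3,4-dihydro-1H-benzo[c][1,2]oxasiline | CC(C)(C)[Si](c3ccccc3)(c3ccccc3)OC[C@H]1O[Si](C(C)C)(C(C)C)c2c([Si](CC)(CC)CC)cc([C@H](C)O[Si](C(C)C)(C(C)C)C(C)C)cc2[C@@H]1OCc3ccc(OC)cc3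
F5 | step 9 | 2-{(1S,2R)-3-[(tert-butyldiphenylsilyl)oxy]-2-hydroxy-1-[(4-methoxybenzyl)oxy]propyl}-6-(triethylsilyl)-4-{(1S)-1-[(triisopropylsilyl)oxy]ethyl}phenol | CC(C)(C)[Si](c3ccccc3)(c3ccccc3)OC[C@@H](O)[C@@H](OCc3ccc(OC)cc3)c1cc(cc([Si](CC)(CC)CC)c1O)[C@H](C)O[Si](C(C)C)(C(C)C)C(C)C
F6 | step 11 | [(2S,3S)-7-iodo-3-[(4-methoxybenzyl)oxy]-5-{(1S)-1-[(triisopropylsilyl)oxy]ethyl}-2,3-dihydrobenzofuran-2-yl]methanol | OC[C@@H]1Oc2c(I)cc([C@H](C)O[Si](C(C)C)(C(C)C)C(C)C)cc2[C@@H]1OCc3ccc(OC)cc3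
F7 | step 13 | (2S,3S)-2-(2,2-dibromovinyl)-3-[(4-methoxybenzyl)oxy]-5-{(1S)-1-[(triisopropylsilyl)oxy]ethyl}-2,3-dihydrobenzofuran | BrC(Br)=C[C@@H]1Oc2ccc([C@H](C)O[Si](C(C)C)(C(C)C)C(C)C)cc2[C@@H]1OCc3ccc(OC)cc3
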